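The route builds the aromatic ring on the terpene instead of joining a phloroglucinol to a neopentyl-type carbon. The feature used is the 2-alkylphloroglucinol ring: its ipso carbon sits on the benzylic CH C7' (bonded to quaternary C4 of the cyclopentanone ring), with oxygens on both ortho carbons and the para carbon. In one thermal operation a siloxyalkyne on C7' and 3-ethoxycyclobutenone form three arene C–C bonds and the benzene ring, with the three oxygens differentiated (OH, OSi, OEt) and two CH sites left for formylation. The precursor is a triisopropylsiloxyalkyne carrying the ledene-derived cyclopropane and a cyclopentene, C4 and C7' having been set by an Ireland–Claisen rearrangement.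

Key step: step 9

Remarks on the chemistry
- Atom labels: C1 ring carbonyl carbon, C2/C3 ring CH2, C4 quaternary ring carbon, C5 ring CH, C6/C7 cyclopropane CH, C8/C9 chain CH2, C10 chain carbonyl carbon, C11 CMe2, C7' benzylic CH.
- The C6/C7 configuration of (+)-ledene is already that of the target; C4, C5 and C7' are rebuilt.
- Assumption: the Ireland–Claisen step passes through a chair-like transition state.
- Assumption: the C5 epimer with the cyclopropyl group trans to the C7' arm is the thermodynamic one. Hydroboration is expected to give the other epimer first, so an equilibration is built into step 12.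
- The free phenol from the key step is silylated before borane and oxidant are used.

Step 1
Reactants: 1 (+)-ledene
Product: 3 seco-diketone (C1 cyclopentanone; C10 methyl ketone), via secondary ozonide 2 (not isolated)
Conditions: O3, CH2Cl2, −78 °C; then PPh3, −78 °C → rt
Reagents that add atoms: ozone, [O-][O+]=O
Why: Ozonolysis cleaves the only C=C (tetrasubstituted C1=C10), the tethered carbonyl oxide and ketone closing to the ozonide that PPh3 reduces, while the cyclopropane and the C4, C5, C6 and C7 centres are untouched.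

Step 2
Reactants: 3 seco-diketone
Product: 4 keto ketal (C10 as 1,3-dioxolane)
Conditions: Me3SiOCH2CH2OSiMe3 (1.1 equiv), Me3SiOTf (cat.), CH2Cl2, −78 °C; pyridine quench
Reagents that add atoms: 1,2-bis(trimethylsiloxy)ethane, C[Si](C)(C)OCCO[Si](C)(C)C
Why: Silyl-triflate-catalysed ketalisation (Noyori conditions) at low temperature should select the unhindered methyl ketone C10 over the α-branched cyclopentanone C1 and, being non-enolising, avoids aldol closure of the 1,7-diketone.

Step 3
Reactants: 4 keto ketal
Product: 6 cyclopentenone (C4=C5 alkene conjugated to C1=O), via trimethylsilyl enol ether 5 (not isolated)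
Conditions: Me3SiCl, Et3N, DMF, 90 °C; pentane extraction; then Pd(OAc)2 (1.05 equiv), MeCN, rt
Reagents that add atoms: none
Why: Thermodynamic silylation gives mainly the tetrasubstituted C1=C5 enol ether and Saegusa–Ito oxidation then palladates C5 and removes the C4 hydrogen by β-hydride elimination (elimination toward the cyclopropane would give a strained alkylidenecyclopropane), erasing the C4 and C5 stereocentres on purpose.

Step 4
Reactants: 6 cyclopentenone
Product: 7 (1R)-allylic alcohol
Conditions: (S)-Me-CBS [(S)-2-methyl-5,5-diphenyl-3,4-propano-1,3,2-oxazaborolidine, 0.2 equiv], BH3·SMe2 (0.7 equiv), THF, −20 °C; MeOH quench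
Reagents that add atoms: none
Why: Corey–Bakshi–Shibata reduction with the α-substituted alkene arm as the large group and the ring CH2 as the small one should give the (1R)-alcohol by analogy with aryl methyl ketones, the catalyst overriding the remote cyclopropane stereocentres.

Step 5
Reactants: 7 (1R)-allylic alcohol; 8 4-methylpentanoic acid
Product: 9 (1R)-cyclopentenyl 4-methylpentanoate
Conditions: DCC, DMAP (cat.), CH2Cl2, 0 °C → rt
Reagents that add atoms: none
Why: Steglich esterification acylates the secondary allylic alcohol under neutral conditions with retention at C1 and without ionising the allylic system.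

Step 6
Reactants: 9 (1R)-cyclopentenyl 4-methylpentanoate
Product: 12 carboxylic acid (quaternary C4; C7' bearing H and isobutyl and CO2H; C5=C1 alkene), via silyl ketene acetal 10 (not isolated), via trimethylsilyl ester 11 (not isolated)
Conditions: LiN(iPr)2 (LDA), THF, −78 °C; Me3SiCl/Et3N, −78 °C → rt, then 65 °C; 1 M NaOH, then citric acid to pH 4
Reagents that add atoms: none
Why: Ireland–Claisen rearrangement in which kinetic enolisation in THF places the isobutyl group cis to the allylic oxygen, the suprafacial [3,3] shift delivers C7' to the C4 face that carried the C1 oxygen (setting quaternary C4), and a chair-like transition state, expected because the C5 substituent penalises the boat, sets C7' as the target requires.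

Step 7
Reactants: 12 carboxylic acid
Product: 13 methyl ester
Conditions: MeI, K2CO3, DMF, rt
Reagents that add atoms: iodomethane, CI
Why: Carboxylate O-alkylation (SN2 on MeI) gives the methyl ester without enolising the hindered C7' centre.

Step 8
Reactants: 13 methyl ester
Product: 15 triisopropylsiloxyalkyne (C7'–C≡C–OSi), via lithium ynolate 14 (not isolated)
Conditions: CH2Br2, lithium 2,2,6,6-tetramethylpiperidide (LiTMP), THF, −78 °C; n-BuLi, −78 → 0 °C; then iPr3SiOTf, −78 → 0 °C
Reagents that add atoms: dibromomethane, BrCBr; triisopropylsilyl trifluoromethanesulfonate, CC(C)[Si](OS(=O)(=O)C(F)(F)F)(C(C)C)C(C)C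
Why: Kowalski ester homologation in which LiCHBr2 adds to the ester, the dibromo ketone enolate undergoes Br/Li exchange and 1,2-shift of C7' with retention to the ynolate, and the bulky silyl triflate traps it on oxygen.

Step 9
Reactants: 15 triisopropylsiloxyalkyne; 16 3-ethoxycyclobut-2-en-1-one
Product: 21 differentiated 2-alkylphloroglucinol (OH; OSi(iPr)3; OEt para to C7'), via 3-ethoxyvinylketene 17 (not isolated), via vinylcyclobutenone adduct 18 (not isolated), via dienylketene 19 (not isolated), via cyclohexadienone 20 (not isolated)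
Conditions: 16 (1.5 equiv), PhMe, 80 °C then 110 °C, argon, sealed tube
Reagents that add atoms: none
Why: Heating opens 16 by 4π electrocyclic ring opening to vinylketene 17, whose carbonyl carbon is attacked by the nucleophilic C7'-bearing alkyne carbon in a [2+2] cycloaddition to 18; a second 4π opening gives dienylketene 19, which closes the six-membered ring by 6π electrocyclisation (ketene carbon to terminal CH2) to 20 and tautomerises to the phenol. This is a Danheiser benzannulation of a cyclobutenone with a siloxyalkyne, here applied to an alkoxy-substituted cyclobutenone and a branched alkyne. No stereocentre is formed, and C4, C7', C6 and C7 are untouched because all bond making occurs at the sp carbons beyond C7'. The selectivity needed is regiochemical: the oxygen-polarised alkyne bonds through its alkyl-bearing carbon to the ketene carbonyl carbon, which places C7' between the new phenol carbon and the siloxy carbon and the ethoxy group para to C7'. Chemoselectivity rests on the low ketenophilicity of the hindered trisubstituted cyclopentene and the inertness of the dioxolane under neutral thermal conditions.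

Step 10
Reactants: 21 differentiated 2-alkylphloroglucinol
Product: 22 bis(triisopropylsilyl) ether
Conditions: iPr3SiOTf, 2,6-lutidine, CH2Cl2, 0 °C → rt
Reagents that add atoms: triisopropylsilyl trifluoromethanesulfonate, CC(C)[Si](OS(=O)(=O)C(F)(F)F)(C(C)C)C(C)C
Why: Phenol silylation with the silyl triflate removes the oxidisable free phenol before borane and periodinane chemistry and makes both flanking oxygens identical for one later deprotection.

Step 11
Reactants: 22 bis(triisopropylsilyl) ether
Product: 24 C1 alcohol (C5 epimer of the target series), via alkylborane 23 (not isolated)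
Conditions: BH3·THF (3 equiv), THF, 0 °C → rt; then 30% H2O2, 1 M NaOH, 0 °C
Reagents that add atoms: hydrogen peroxide, OO
Why: Hydroboration–oxidation puts boron on the less substituted C1 and hydrogen on C5 by syn addition from the methyl face of C4 (anti to the bulky C7' arm), so the C1 alcohol should form as the C5 epimer that step 12 corrects.

Step 12
Reactants: 24 C1 alcohol
Product: 26 C1 ketone with the target C5 configuration, via C5-epimeric ketone 25 (not isolated)
Conditions: Dess–Martin periodinane, CH2Cl2, 0 °C → rt; aqueous Na2S2O3/NaHCO3 wash; then KOt-Bu (0.3 equiv), t-BuOH/THF, 0 °C → rt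
Reagents that add atoms: none
Why: Dess–Martin oxidation gives the C1 ketone and alkoxide-catalysed enolisation toward C5 (thermodynamic epimerisation) should move the cyclopropyl group trans to the bulky C7' arm, which is the C5 configuration of the target, while the dioxolane blocks any aldol with C10.

Step 13
Reactants: 26 C1 ketone
Product: 28 resorcinol diketone (two free OH; OEt; C1 and C10 ketones), via resorcinol ketal 27 (not isolated)
Conditions: Bu4NF (3 equiv), THF, 0 °C → rt; then 1 M HCl, rt
Reagents that add atoms: water, O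
Why: Fluoride cleaves both aryl silyl ethers and aqueous acid then hydrolyses the dioxolane (acetal hydrolysis), so that no acetal is exposed to the Lewis acid of the formylation.

Step 14
Reactants: 28 resorcinol diketone
Product: 29 diformyl ethyl ether
Conditions: Cl2CHOMe (3 equiv), TiCl4 (5 equiv), CH2Cl2, −78 → 0 °C; then ice-cold 1 M HCl, rt
Reagents that add atoms: dichloromethyl methyl ether, COC(Cl)Cl; water, O
Why: Rieche formylation, in which both ring CH positions are ortho or para to all three oxygens and each is ortho to a titanium phenoxide, so double electrophilic substitution at low temperature should be fast enough to spare the cyclopropane and the unenolised ketones.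

Step 15
Reactants: 29 diformyl ethyl ether
Product: 30 CNP0217082.3 (target)
Conditions: BCl3 (4 equiv), CH2Cl2, −78 → 0 °C; then H2O
Reagents that add atoms: none
Why: Chelation-assisted Lewis-acid ether cleavage, BCl3 bridging the ether oxygen and a flanking formyl oxygen, should remove the ethyl group at low temperature, where the cyclopropane, ketones and aldehydes should persist.

Compound list
1 | (+)-ledene, (1aR,7R,7aS,7bR) | CC1=C2CC[C@@H](C)[C@H]2[C@H]3[C@@H](CC1)C3(C)C | starting material
2 | secondary ozonide of 1 (1,2,4-trioxolane spanning C1 and C10, acetal carbons as formed) | CC12CC[C@@H]3[C@H]([C@@H]4[C@H](C)CCC4(OO1)O2)C3(C)C | intermediate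
3 | seco-diketone: 3-methylcyclopentanone bearing at C5 the cis-2,2-dimethyl-3-(3-oxobutyl)cyclopropyl group, C4/C5/C6/C7 as in ledene | CC(=O)CC[C@@H]1[C@H]([C@H]2C(=O)CC[C@H]2C)C1(C)C | intermediate
4 | keto ketal: 3 with C10 as 1,3-dioxolane | CC1(CC[C@@H]2[C@H]([C@H]3C(=O)CC[C@H]3C)C2(C)C)OCCO1 | intermediate
5 | trimethylsilyl enol ether of 4 (C1=C5) | CC1(CC[C@@H]2[C@H](C3=C(O[Si](C)(C)C)CC[C@H]3C)C2(C)C)OCCO1 | intermediate
6 | cyclopentenone: 3-methylcyclopent-2-en-1-one with the cyclopropyl group on the α-carbon C5, dioxolane at C10 | CC1(CC[C@@H]2[C@H](C3=C(C)CCC3=O)C2(C)C)OCCO1 | intermediate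
7 | (1R)-allylic alcohol from 6 | CC1(CC[C@@H]2[C@H](C3=C(C)CC[C@H]3O)C2(C)C)OCCO1 | intermediate
8 | 4-methylpentanoic acid | CC(C)CCC(=O)O | starting material
9 | 4-methylpentanoate of 7 | CC1(CC[C@@H]2[C@H](C3=C(C)CC[C@H]3OC(=O)CCC(C)C)C2(C)C)OCCO1 | intermediate
10 | (E)-O-trimethylsilyl ketene acetal of 9 (isobutyl cis to the allylic oxygen) | CC1(CC[C@@H]2[C@H](C3=C(C)CC[C@H]3O/C(O[Si](C)(C)C)=C\CC(C)C)C2(C)C)OCCO1 | intermediate
11 | trimethylsilyl ester of 12 | CC1(CC[C@@H]2[C@H](C3=CCC[C@]3(C)[C@@H](CC(C)C)C(=O)O[Si](C)(C)C)C2(C)C)OCCO1 | intermediate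
12 | carboxylic acid: cyclopent-1-ene (C5=C1) with quaternary C4 (methyl and C7'), C7' carrying H, isobutyl and CO2H | CC1(CC[C@@H]2[C@H](C3=CCC[C@]3(C)[C@@H](CC(C)C)C(=O)O)C2(C)C)OCCO1 | intermediate
13 | methyl ester of 12 | CC1(CC[C@@H]2[C@H](C3=CCC[C@]3(C)[C@@H](CC(C)C)C(=O)OC)C2(C)C)OCCO1 | intermediate
14 | lithium ynolate (C7'–C≡C–OLi) | CC1(CC[C@@H]2[C@H](C3=CCC[C@]3(C)[C@@H](CC(C)C)C#CO[Li])C2(C)C)OCCO1 | intermediate
15 | triisopropylsiloxyalkyne (key-step precursor) | CC1(CC[C@@H]2[C@H](C3=CCC[C@]3(C)[C@@H](CC(C)C)C#CO[Si](C(C)C)(C(C)C)C(C)C)C2(C)C)OCCO1 | intermediate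
16 | 3-ethoxycyclobut-2-en-1-one | CCOC1=CC(=O)C1 | starting material
17 | 3-ethoxyvinylketene (3-ethoxybuta-1,3-dien-1-one) | C=C(OCC)C=C=O | intermediate
18 | vinylcyclobutenone adduct: 4-(1-ethoxyvinyl)-3-(triisopropylsiloxy)cyclobut-2-en-1-one with C7' on C2 (ring CH as formed) | CC1(CC[C@@H]2[C@H](C3=CCC[C@]3(C)[C@@H](CC(C)C)C3=C(O[Si](C(C)C)(C(C)C)C(C)C)C(C(=C)OCC)C3=O)C2(C)C)OCCO1 | intermediate
19 | dienylketene from 18 | CC1(CC[C@@H]2[C@H](C3=CCC[C@]3(C)[C@@H](CC(C)C)C(=C=O)/C(O[Si](C(C)C)(C(C)C)C(C)C)=C\C(=C)OCC)C2(C)C)OCCO1 | intermediate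
20 | cyclohexa-2,4-dienone tautomer of 21 | CC1(CC[C@@H]2[C@H](C3=CCC[C@]3(C)[C@@H](CC(C)C)C3=C(O[Si](C(C)C)(C(C)C)C(C)C)C=C(OCC)CC3=O)C2(C)C)OCCO1 | intermediate
21 | differentiated 2-alkylphloroglucinol (OH, OSi(iPr)3, OEt), key-step product | CC1(CC[C@@H]2[C@H](C3=CCC[C@]3(C)[C@@H](CC(C)C)c3c(O)cc(OCC)cc3O[Si](C(C)C)(C(C)C)C(C)C)C2(C)C)OCCO1 | intermediate
22 | bis(triisopropylsilyl) ether of 21 | CC1(CC[C@@H]2[C@H](C3=CCC[C@]3(C)[C@@H](CC(C)C)c3c(O[Si](C(C)C)(C(C)C)C(C)C)cc(OCC)cc3O[Si](C(C)C)(C(C)C)C(C)C)C2(C)C)OCCO1 | intermediate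
23 | C1 alkylborane (B and H-5 on the methyl face) | CC1(CC[C@@H]2[C@H]([C@@H]3[C@@H](B)CC[C@]3(C)[C@@H](CC(C)C)c3c(O[Si](C(C)C)(C(C)C)C(C)C)cc(OCC)cc3O[Si](C(C)C)(C(C)C)C(C)C)C2(C)C)OCCO1 | intermediate
24 | C1 alcohol (OH and H-5 on the methyl face; cyclopropyl cis to the C7' arm) | CC1(CC[C@@H]2[C@H]([C@@H]3[C@@H](O)CC[C@]3(C)[C@@H](CC(C)C)c3c(O[Si](C(C)C)(C(C)C)C(C)C)cc(OCC)cc3O[Si](C(C)C)(C(C)C)C(C)C)C2(C)C)OCCO1 | intermediate
25 | C1 ketone, C5 epimer (cyclopropyl cis to the C7' arm) | CC1(CC[C@@H]2[C@H]([C@@H]3C(=O)CC[C@]3(C)[C@@H](CC(C)C)c3c(O[Si](C(C)C)(C(C)C)C(C)C)cc(OCC)cc3O[Si](C(C)C)(C(C)C)C(C)C)C2(C)C)OCCO1 | intermediate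
26 | C1 ketone, target C5 configuration (cyclopropyl trans to the C7' arm) | CC1(CC[C@@H]2[C@H]([C@H]3C(=O)CC[C@]3(C)[C@@H](CC(C)C)c3c(O[Si](C(C)C)(C(C)C)C(C)C)cc(OCC)cc3O[Si](C(C)C)(C(C)C)C(C)C)C2(C)C)OCCO1 | intermediate
27 | resorcinol ketal (both silyl groups removed) | CC1(CC[C@@H]2[C@H]([C@H]3C(=O)CC[C@]3(C)[C@@H](CC(C)C)c3c(O)cc(OCC)cc3O)C2(C)C)OCCO1 | intermediate
28 | resorcinol diketone | CC(=O)CC[C@@H]1[C@H]([C@H]2C(=O)CC[C@]2(C)[C@@H](CC(C)C)c2c(O)cc(OCC)cc2O)C1(C)C | intermediate
29 | diformyl ethyl ether | CC(=O)CC[C@@H]1[C@H]([C@H]2C(=O)CC[C@]2(C)[C@@H](CC(C)C)c2c(O)c(C=O)c(OCC)c(C=O)c2O)C1(C)C | intermediate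
30 | CNP0217082.3, (4R,5R,6R,7R,7'R) | CC(=O)CC[C@@H]1[C@H]([C@H]2C(=O)CC[C@]2(C)[C@@H](CC(C)C)c2c(O)c(C=O)c(O)c(C=O)c2O)C1(C)C | target

Total step count: 15. Longest linear sequence: 15 steps (1 → 30); 8 and 16 are purchased.

Steps most likely to fail

Step 9. The vinylketene released by thermal ring opening may oligomerise or acylate the product phenol faster than the congested siloxyalkyne captures it, and long heating may let the siloxyalkyne isomerise by silyl migration. The fallback sets out from 15 and separates ketene generation from the thermal cascade. Ketene 17 is generated at 0 °C by slow addition of Et3N to (E)-3-ethoxybut-2-enoyl chloride in CH2Cl2 in the presence of 15 (base-induced 1,4-dehydrochlorination), and the [2+2] adduct 18 is isolated. Adduct 18 alone is then warmed in toluene at 80 °C, where 4π opening and 6π closure give 21, the point of return.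

Step 6. Chair-like and boat-like pathways may compete, which would erode selectivity at C7', and the congested ketene acetal may decompose before it rearranges onto the tetrasubstituted alkene. The fallback sets out from 7 and takes C7' out of the rearrangement. Acetylation (Ac2O, pyridine, DMAP) gives the allylic acetate F1. Its Ireland–Claisen rearrangement (LDA, Me3SiCl, THF, −78 → 65 °C) gives the C4 acetic acid F2 with the same chirality transfer to C4 and a less hindered ketene acetal. Activation with pivaloyl chloride/Et3N and lithiated (R)-4-benzyloxazolidin-2-one gives the imide F3. Auxiliary-controlled enolate alkylation (NaN(SiMe3)2, 3-bromo-2-methylpropene, THF, −78 → −40 °C) gives the methallyl imide F4 with C7' set by the auxiliary. Hydrogenation with RhCl(PPh3)3/H2 reduces only the 1,1-disubstituted alkene and gives the isobutyl imide F5. LiOH/H2O2 then releases acid 12, the point of return.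

Step 8. Addition of LiCHBr2 to the congested ester carbonyl may be slower than decomposition of the carbenoid, so the ynolate would not form. The fallback sets out from 13 and reaches the ynolate by oxidation of an acetylide instead of rearrangement. LiAlH4 reduction gives the primary alcohol F6 and Dess–Martin oxidation gives the aldehyde F7. Ohira–Bestmann homologation (dimethyl (1-diazo-2-oxopropyl)phosphonate, K2CO3, MeOH, 0 °C) gives the terminal alkyne F8. Deprotonation with n-BuLi, oxygen transfer from LiOOt-Bu (from t-BuOOH and LiN(SiMe3)2, THF, −78 → 0 °C) to give ynolate 14, and trapping with iPr3SiOTf return the route to 15.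

Further compounds
F0 | step 9 | none | none
F1 | step 6 | allylic acetate of 7 | CC1(CC[C@@H]2[C@H](C3=C(C)CC[C@H]3OC(C)=O)C2(C)C)OCCO1
F2 | step 6 | C4 acetic acid (quaternary C4 carrying CH2CO2H; C5=C1 alkene) | CC1(CC[C@@H]2[C@H](C3=CCC[C@]3(C)CC(=O)O)C2(C)C)OCCO1
F3 | step 6 | N-acyl (R)-4-benzyloxazolidin-2-one of F2 | CC1(CC[C@@H]2[C@H](C3=CCC[C@]3(C)CC(=O)N3[C@H](Cc4ccccc4)COC3=O)C2(C)C)OCCO1
F4 | step 6 | C7'-methallyl imide | CC1(CC[C@@H]2[C@H](C3=CCC[C@]3(C)[C@@H](CC(C)=C)C(=O)N3[C@H](Cc4ccccc4)COC3=O)C2(C)C)OCCO1
F5 | step 6 | C7'-isobutyl imide | CC1(CC[C@@H]2[C@H](C3=CCC[C@]3(C)[C@@H](CC(C)C)C(=O)N3[C@H](Cc4ccccc4)COC3=O)C2(C)C)OCCO1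
F6 | step 8 | primary alcohol (C7'–CH2OH) | CC1(CC[C@@H]2[C@H](C3=CCC[C@]3(C)[C@@H](CC(C)C)CO)C2(C)C)OCCO1
F7 | step 8 | aldehyde (C7'–CHO) | CC1(CC[C@@H]2[C@H](C3=CCC[C@]3(C)[C@@H](CC(C)C)C=O)C2(C)C)OCCO1
F8 | step 8 | terminal alkyne (C7'–C≡CH) | CC1(CC[C@@H]2[C@H](C3=CCC[C@]3(C)[C@@H](CC(C)C)C#C)C2(C)C)OCCO1
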